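**Assumption (one line):** the facial sense of the two catalytic asymmetric cycloadditions (steps 3 and 6) is taken from the published models for these catalyst families and is not verified; if either runs the other way, the mirror-image catalyst or ligand is used.

## Retrosynthetic overview

1. Target 20 comes from hydrolysis of cyclic anhydride 19, which carries both acids through the route without extra atoms.
2. 19 is cut at the bond between the quaternary ring A carbon and the bicyclic CH: tertiary-radical conjugate addition of bromide 18 to bicyclic enone 8.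
3. 8 comes from 7, made in one flask from two achiral, acyclic partners (2-methylidenepent-4-ynal 3 and silyloxydiene 5) by an enantioselective Diels–Alder reaction followed by gold-catalysed carbocyclisation; rings C and D form together.
4. 18 comes from ring A lactone 13, made by a template-directed enantioselective Diels–Alder reaction of dienol 10 with methyl methacrylate, then oxidation to the anhydride and hydrobromination.
5. Ring order: rings C and D (step 3) and ring A (step 6) are built in parallel; the ring systems are joined in step 10.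

## Route

Step 1
Reactants: 1 pent-4-yn-1-ol
Product: 3 2-methylidenepent-4-ynal, via pent-4-ynal 2 (not isolated)
Conditions: TEMPO (10 mol%), PhI(OAc)2 (1.1 equiv), CH2Cl2, rt; NaHCO3 wash; then 37% aq. CH2O, pyrrolidine (10 mol%), EtCO2H (10 mol%), i-PrOH, 45 °C
Reagents that add atoms: formaldehyde C=O
Why: Oxoammonium (TEMPO/PhI(OAc)2) oxidation stops at the aldehyde and tolerates the terminal alkyne, and the amine-catalysed Mannich condensation/elimination with formaldehyde (organocatalytic α-methylenation) gives the 2-substituted acrolein; no stereocentre is formed.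

Step 2
Reactants: 4 but-3-en-2-one
Product: 5 tert-butyl(buta-1,3-dien-2-yloxy)dimethylsilane
Conditions: TBSOTf, Et3N, Et2O, 0 °C
Reagents that add atoms: tert-butyldimethylsilyl trifluoromethanesulfonate CC(C)(C)[Si](C)(C)OS(=O)(=O)C(F)(F)F
Why: Soft enolisation of the methyl ketone (silyl triflate/amine) gives the 2-silyloxydiene; no stereocentre is formed.

Step 3
Reactants: 3 2-methylidenepent-4-ynal; 5 tert-butyl(buta-1,3-dien-2-yloxy)dimethylsilane
Product: 7 (1R,5R)-6-methylidene-4-oxobicyclo[3.2.1]octane-1-carbaldehyde, via silyl enol ether 6 (not isolated)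
Conditions: (R)-o-tolyl-CBS oxazaborolidine·Tf2NH (20 mol%), CH2Cl2, −78 to −40 °C; then 2,6-di-tert-butylpyridine (25 mol%), Ph3PAuNTf2 (5 mol%), MeOH (5 equiv), rt
Reagents that add atoms: none
Why: Proposed new method: one-pot merger of an enantioselective Diels–Alder reaction with a Conia-ene-type 5-exo-dig carbocyclisation, in which the cationic oxazaborolidinium Lewis acid binds the 2-substituted acrolein s-trans and lets the diene add para-selectively to one enantioface, fixing the quaternary carbon of 6 (its only stereocentre, defined solely by the position of the enol ether, hence the base buffer before methanol is added), after which Ph3PAu+ activates the alkyne for attack by the enol ether carbon so that both bridgeheads of 7 follow from that one centre; the closest known reactions are Corey's cationic oxazaborolidine Diels–Alder reactions of 2-substituted acroleins with 2-silyloxydienes, Toste's gold-catalysed cyclisation of silyl enol ethers onto alkynes and the racemic ZnBr2-mediated Diels–Alder/carbocyclisation cascades.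

Step 4
Reactants: 7 (1R,5R)-6-methylidene-4-oxobicyclo[3.2.1]octane-1-carbaldehyde
Product: 8 (1R,5R)-6-methylidene-4-oxobicyclo[3.2.1]oct-2-ene-1-carbaldehyde
Conditions: IBX (2 equiv), DMSO/PhF (1:2), 70 °C
Reagents that add atoms: none
Why: IBX dehydrogenation (Nicolaou) of the ketone can only go toward the methylene side because the other α-carbon is a bridgehead (Bredt), so a single enone forms; the aldehyde has no α-hydrogen and both stereocentres are untouched.

Step 5
Reactants: 9 (2E)-3-methylpent-2-en-4-yn-1-ol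
Product: 10 (2E)-3-methylpenta-2,4-dien-1-ol
Conditions: H2 (1 atm), Pd/CaCO3 poisoned with Pb(OAc)2, quinoline, EtOAc, rt
Reagents that add atoms: none
Why: Lindlar semihydrogenation reduces the terminal alkyne to the vinyl group and leaves the trisubstituted alkene and its E geometry intact.

Step 6
Reactants: 10 (2E)-3-methylpenta-2,4-dien-1-ol; 11 methyl 2-methylprop-2-enoate
Product: 13 (3aS,7aR)-4,7a-dimethyl-3a,6,7,7a-tetrahydro-2-benzofuran-1(3H)-one, via hydroxy ester 12 (not isolated)
Conditions: MeMgBr (1.0 equiv), Me2Zn (20 mol%), (R)-BINOL (20 mol%), CH2Cl2, 0 °C to rt; aq. NH4Cl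
Reagents that add atoms: none
Why: Template-directed (self-assembled, Ward-type) Diels–Alder reaction in which the bromomagnesium alkoxide (ROMgBr) of 10 and the ester carbonyl are held on one Lewis acid so that the carbinol-bearing diene terminus bonds to the α-carbon of the methacrylate with the ester endo, the chiral complex formed from Me2Zn and (R)-BINOL shields one face, and the cis hydroxy ester lactonises at once, setting the quaternary (7aR) and adjacent tertiary (3aS) centres.

Step 7
Reactants: 13 (3aS,7aR)-4,7a-dimethyl-3a,6,7,7a-tetrahydro-2-benzofuran-1(3H)-one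
Product: 16 (1R,2S)-1,3-dimethylcyclohex-3-ene-1,2-dicarboxylic acid, via potassium hydroxy carboxylate 14 (not isolated), via formyl acid 15 (not isolated)
Conditions: KOH (1.2 equiv), H2O/THF, 60 °C; then TEMPO (5 mol%), NaBr (10 mol%), NaOCl (2.2 equiv), pH 10, 0 °C; HCl to pH 2
Reagents that add atoms: potassium hydroxide [K+].[OH-]; water O
Why: Saponification opens the γ-lactone and the aqueous TEMPO/NaOCl oxidation at pH 10 (where the hydroxy acid stays open) takes the primary alcohol through the aldehyde hydrate to the carboxylate; neither stereocentre is touched.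

Step 8
Reactants: 16 (1R,2S)-1,3-dimethylcyclohex-3-ene-1,2-dicarboxylic acid
Product: 17 (3aS,7aR)-4,7a-dimethyl-3a,6,7,7a-tetrahydro-2-benzofuran-1,3-dione
Conditions: Ac2O, 100 °C; evaporate
Reagents that add atoms: none
Why: Dehydration of the cis-1,2-diacid to the five-membered cyclic anhydride, which masks both acids and rigidifies ring A; stereocentres unchanged.

Step 9
Reactants: 17 (3aS,7aR)-4,7a-dimethyl-3a,6,7,7a-tetrahydro-2-benzofuran-1,3-dione
Product: 18 (3aS,4R,7aR)-4-bromo-4,7a-dimethylhexahydro-2-benzofuran-1,3-dione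
Conditions: HBr (g), CH2Cl2, −40 to 0 °C; used crude
Reagents that add atoms: hydrogen bromide Br
Why: Markovnikov hydrobromination through the tertiary cation gives the tertiary bromide; the configuration at the bromine-bearing carbon (mixture of epimers, major shown) is irrelevant because it becomes a planar radical in step 10.

Step 10
Reactants: 18 (3aS,4R,7aR)-4-bromo-4,7a-dimethylhexahydro-2-benzofuran-1,3-dione; 8 (1R,5R)-6-methylidene-4-oxobicyclo[3.2.1]oct-2-ene-1-carbaldehyde
Product: 19 (1R,2S,5R)-2-[(3aS,4S,7aR)-4,7a-dimethyl-1,3-dioxooctahydro-2-benzofuran-4-yl]-6-methylidene-4-oxobicyclo[3.2.1]octane-1-carbaldehyde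
Conditions: 18 (1.5 equiv), (TMS)3SiH (1.5 equiv, slow addition), Et3B (0.3 equiv)/air, PhH, rt
Reagents that add atoms: none
Why: Giese radical conjugate addition in which bromine abstraction by the silyl radical gives the tertiary ring A radical, which reacts on its face anti to the cis-fused anhydride and adds to the enone β-carbon on the face opposite to the two-carbon bridge, setting the new quaternary centre (4S) and the adjacent tertiary centre (2S) before the α-keto radical is reduced by the silane; the aldehyde and the unactivated methylidene are not attacked by the nucleophilic radical.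

Step 11
Reactants: 19 (1R,2S,5R)-2-[(3aS,4S,7aR)-4,7a-dimethyl-1,3-dioxooctahydro-2-benzofuran-4-yl]-6-methylidene-4-oxobicyclo[3.2.1]octane-1-carbaldehyde
Product: 20 (1R,2S,3S)-3-[(1R,2S,5R)-1-formyl-6-methylidene-4-oxobicyclo[3.2.1]octan-2-yl]-1,3-dimethylcyclohexane-1,2-dicarboxylic acid
Conditions: H2O/THF (1:1), 2,6-lutidine (cat.), 40 °C; dilute HCl wash
Reagents that add atoms: water O
Why: Near-neutral hydrolysis of the cyclic anhydride gives the cis-diacid without enolising the ketone or touching the aldehyde; no stereocentre is affected.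

## Compound list

1 | pent-4-yn-1-ol | C#CCCCO | starting material
2 | pent-4-ynal | C#CCCC=O | intermediate
3 | 2-methylidenepent-4-ynal | C#CCC(=C)C=O | intermediate
4 | but-3-en-2-one | CC(=O)C=C | starting material
5 | tert-butyl(buta-1,3-dien-2-yloxy)dimethylsilane | C=CC(=C)O[Si](C)(C)C(C)(C)C | intermediate
6 | (1R)-4-[(tert-butyldimethylsilyl)oxy]-1-(prop-2-yn-1-yl)cyclohex-3-ene-1-carbaldehyde | C#CC[C@]1(C=O)CC=C(O[Si](C)(C)C(C)(C)C)CC1 | intermediate
7 | (1R,5R)-6-methylidene-4-oxobicyclo[3.2.1]octane-1-carbaldehyde | C=C1C[C@]2(C=O)C[C@H]1C(=O)CC2 | intermediate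
8 | (1R,5R)-6-methylidene-4-oxobicyclo[3.2.1]oct-2-ene-1-carbaldehyde | C=C1C[C@]2(C=O)C[C@H]1C(=O)C=C2 | intermediate
9 | (2E)-3-methylpent-2-en-4-yn-1-ol | C#C/C(C)=C/CO | starting material
10 | (2E)-3-methylpenta-2,4-dien-1-ol | C=C/C(C)=C/CO | intermediate
11 | methyl 2-methylprop-2-enoate | C=C(C)C(=O)OC | starting material
12 | methyl (1R,2S)-2-(hydroxymethyl)-1,3-dimethylcyclohex-3-ene-1-carboxylate | CC1=CCC[C@@](C)(C(=O)OC)[C@H]1CO | intermediate
13 | (3aS,7aR)-4,7a-dimethyl-3a,6,7,7a-tetrahydro-2-benzofuran-1(3H)-one | CC1=CCC[C@@]2(C)C(=O)OC[C@@H]12 | intermediate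
14 | potassium (1R,2S)-2-(hydroxymethyl)-1,3-dimethylcyclohex-3-ene-1-carboxylate | CC1=CCC[C@@](C)(C(=O)[O-])[C@H]1CO.[K+] | intermediate
15 | (1R,2S)-2-formyl-1,3-dimethylcyclohex-3-ene-1-carboxylic acid | CC1=CCC[C@@](C)(C(=O)O)[C@H]1C=O | intermediate
16 | (1R,2S)-1,3-dimethylcyclohex-3-ene-1,2-dicarboxylic acid | CC1=CCC[C@@](C)(C(=O)O)[C@H]1C(=O)O | intermediate
17 | (3aS,7aR)-4,7a-dimethyl-3a,6,7,7a-tetrahydro-2-benzofuran-1,3-dione | CC1=CCC[C@@]2(C)C(=O)OC(=O)[C@@H]12 | intermediate
18 | (3aS,4R,7aR)-4-bromo-4,7a-dimethylhexahydro-2-benzofuran-1,3-dione (major C-4 epimer) | C[C@@]1(Br)CCC[C@@]2(C)C(=O)OC(=O)[C@@H]12 | intermediate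
19 | (1R,2S,5R)-2-[(3aS,4S,7aR)-4,7a-dimethyl-1,3-dioxooctahydro-2-benzofuran-4-yl]-6-methylidene-4-oxobicyclo[3.2.1]octane-1-carbaldehyde | C=C1C[C@]2(C=O)C[C@H]1C(=O)C[C@H]2[C@]1(C)CCC[C@@]3(C)C(=O)OC(=O)[C@@H]13 | intermediate
20 | (1R,2S,3S)-3-[(1R,2S,5R)-1-formyl-6-methylidene-4-oxobicyclo[3.2.1]octan-2-yl]-1,3-dimethylcyclohexane-1,2-dicarboxylic acid | C=C1C[C@]2(C=O)C[C@H]1C(=O)C[C@H]2[C@]1(C)CCC[C@@](C)(C(=O)O)[C@H]1C(=O)O | target

## Step count and risks

- **Total steps:** 11.
- **Longest linear sequence:** 7 steps (9 → 10 → 13 → 16 → 17 → 18 → 19 → 20; steps 5–11).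

**Three steps most likely to fail:**

**Step 3 (one-pot Diels–Alder/gold carbocyclisation).** The risks are acid-induced loss of the silyl enol ether before cyclisation, which would erase the only stereochemical information, and poor compatibility of the two catalysts in one flask. The fallback sets out from 3 and 5 and separates the two ring closures. The Diels–Alder reaction is run alone with the (S)-configured oxazaborolidinium catalyst and the enantiomeric adduct (1S)-4-[(tert-butyldimethylsilyl)oxy]-1-(prop-2-yn-1-yl)cyclohex-3-ene-1-carbaldehyde F1 is isolated. Oxidation of its silyl enol ether with IBX·4-methoxypyridine N-oxide gives (1R)-4-oxo-1-(prop-2-yn-1-yl)cyclohex-2-ene-1-carbaldehyde F2; the unsaturation lands in the arm that carried the enol ether, which is why the other catalyst antipode is needed. Soft enolisation (TBSOTf, Et3N) can only go to the α′ side, because the γ-carbon is quaternary, and gives (1R)-4-[(tert-butyldimethylsilyl)oxy]-1-(prop-2-yn-1-yl)cyclohexa-2,4-diene-1-carbaldehyde F3. Ph3PAuNTf2/MeOH then closes ring D and delivers enone 8 directly, so the route is rejoined at 8 and step 4 is skipped.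

**Step 6 (template Diels–Alder with methyl methacrylate).** The α-methyl dienophile is less reactive than the acrylates for which this template reaction is established. The fallback sets out from 10 and moves the quaternary centre to a separate alkylation. The same template reaction with methyl acrylate gives methyl (1R,2R)-2-(hydroxymethyl)-3-methylcyclohex-3-ene-1-carboxylate F4, which lactonises in the flask to (3aR,7aR)-4-methyl-3a,6,7,7a-tetrahydro-2-benzofuran-1(3H)-one F5. Deprotonation with LDA (THF, −78 °C) and methylation with MeI at the ring-fusion carbon from the convex face of the cis-fused lactone comes back to the route at 13.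

**Step 10 (tertiary-radical addition to the hindered enone).** The bond joins a quaternary carbon to a carbon flanked by another quaternary centre, and simple reduction of the radical may win. The fallback sets out from 18 (and uses 3) and makes the same bond on an unhindered acceptor, then builds ring C by cycloaddition. Radical addition of 18 to but-3-yn-2-one ((TMS)3SiH, Et3B/air; cat. I2 to equilibrate to the E isomer) gives (3aS,4S,7aR)-4,7a-dimethyl-4-[(1E)-3-oxobut-1-en-1-yl]hexahydro-2-benzofuran-1,3-dione F6. TBSOTf/Et3N gives (3aS,4S,7aR)-4-[(1E)-3-[(tert-butyldimethylsilyl)oxy]buta-1,3-dien-1-yl]-4,7a-dimethylhexahydro-2-benzofuran-1,3-dione F7. An endo Diels–Alder reaction with 3 under the (S)-configured oxazaborolidinium catalyst (the quaternary carbon is now bonded through the substituted diene terminus, so the other face of 3 must be used) gives (1R,2S)-4-[(tert-butyldimethylsilyl)oxy]-2-[(3aS,4S,7aR)-4,7a-dimethyl-1,3-dioxooctahydro-2-benzofuran-4-yl]-1-(prop-2-yn-1-yl)cyclohex-3-ene-1-carbaldehyde F8. Mild acid work-up gives (1R,2S)-2-[(3aS,4S,7aR)-4,7a-dimethyl-1,3-dioxooctahydro-2-benzofuran-4-yl]-4-oxo-1-(prop-2-yn-1-yl)cyclohexane-1-carbaldehyde F9. TBSOTf/Et3N enolises toward the unhindered methylene remote from the ring A substituent to give (1R,6S)-4-[(tert-butyldimethylsilyl)oxy]-6-[(3aS,4S,7aR)-4,7a-dimethyl-1,3-dioxooctahydro-2-benzofuran-4-yl]-1-(prop-2-yn-1-yl)cyclohex-3-ene-1-carbaldehyde F10, and Ph3PAuNTf2/MeOH closes ring D to come back at 19.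

## Further compounds

F1 | step 3 | (1S)-4-[(tert-butyldimethylsilyl)oxy]-1-(prop-2-yn-1-yl)cyclohex-3-ene-1-carbaldehyde | C#CC[C@@]1(C=O)CC=C(O[Si](C)(C)C(C)(C)C)CC1
F2 | step 3 | (1R)-4-oxo-1-(prop-2-yn-1-yl)cyclohex-2-ene-1-carbaldehyde | C#CC[C@]1(C=O)CCC(=O)C=C1
F3 | step 3 | (1R)-4-[(tert-butyldimethylsilyl)oxy]-1-(prop-2-yn-1-yl)cyclohexa-2,4-diene-1-carbaldehyde | C#CC[C@]1(C=O)CC=C(O[Si](C)(C)C(C)(C)C)C=C1
F4 | step 6 | methyl (1R,2R)-2-(hydroxymethyl)-3-methylcyclohex-3-ene-1-carboxylate | CC1=CCC[C@@H](C(=O)OC)[C@H]1CO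
F5 | step 6 | (3aR,7aR)-4-methyl-3a,6,7,7a-tetrahydro-2-benzofuran-1(3H)-one | CC1=CCC[C@H]2C(=O)OC[C@@H]12
F6 | step 10 | (3aS,4S,7aR)-4,7a-dimethyl-4-[(1E)-3-oxobut-1-en-1-yl]hexahydro-2-benzofuran-1,3-dione | CC(=O)/C=C/[C@]1(C)CCC[C@@]2(C)C(=O)OC(=O)[C@@H]12
F7 | step 10 | (3aS,4S,7aR)-4-[(1E)-3-[(tert-butyldimethylsilyl)oxy]buta-1,3-dien-1-yl]-4,7a-dimethylhexahydro-2-benzofuran-1,3-dione | C=C(O[Si](C)(C)C(C)(C)C)/C=C/[C@]1(C)CCC[C@@]2(C)C(=O)OC(=O)[C@@H]12
F8 | step 10 | (1R,2S)-4-[(tert-butyldimethylsilyl)oxy]-2-[(3aS,4S,7aR)-4,7a-dimethyl-1,3-dioxooctahydro-2-benzofuran-4-yl]-1-(prop-2-yn-1-yl)cyclohex-3-ene-1-carbaldehyde | C#CC[C@]1(C=O)CCC(O[Si](C)(C)C(C)(C)C)=C[C@H]1[C@]1(C)CCC[C@@]2(C)C(=O)OC(=O)[C@@H]12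
F9 | step 10 | (1R,2S)-2-[(3aS,4S,7aR)-4,7a-dimethyl-1,3-dioxooctahydro-2-benzofuran-4-yl]-4-oxo-1-(prop-2-yn-1-yl)cyclohexane-1-carbaldehyde | C#CC[C@]1(C=O)CCC(=O)C[C@H]1[C@]1(C)CCC[C@@]2(C)C(=O)OC(=O)[C@@H]12
F10 | step 10 | (1R,6S)-4-[(tert-butyldimethylsilyl)oxy]-6-[(3aS,4S,7aR)-4,7a-dimethyl-1,3-dioxooctahydro-2-benzofuran-4-yl]-1-(prop-2-yn-1-yl)cyclohex-3-ene-1-carbaldehyde | C#CC[C@]1(C=O)CC=C(O[Si](C)(C)C(C)(C)C)C[C@H]1[C@]1(C)CCC[C@@]2(C)C(=O)OC(=O)[C@@H]12
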